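C8–C9 is made in a one-pot, three-component coupling at a C9 gem-dibromide.

Target: (3R,6'R)-7,8-didehydro-β,ε-caroten-3-ol. Carotenoid numbering is used: ring A = hydroxylated cyclohexene C1–C6, chain C7–C15 and C15'–C7', ring B = cyclohexene C1'–C6'. No ring is formed: ring A (with C3) and ring B (with C6') are bought as enantiopure compounds.
Key disconnection at C9: the C8–C9 (alkyne–alkene) bond and the C9–C19 methyl bond are made in one pot on a C9 gem-dibromide. This unites the ring-A alkyne (C11), Me2Zn (C1) and the ring-B polyene dibromide (C28); only desilylation follows.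
Enabling feature: C9 is the one chain carbon with two carbon substituents, C8 of the C7≡C8 triple bond on ring A and methyl C19, while its partner C10 carries H and C11. The two bromines of a C9=CBr2 precursor therefore differ only in lying trans or cis to C11 and are replaced in that order, which sets the 9E geometry.
Ring-B polyene: (R)-α-ionone, C15 phosphonium salt, Wittig with the C10 dialdehyde (C11'=C12'), two-carbon Wittig homologation (C11=C12), dibromoolefination (C9=C10). Ring-A alkyne: (4R,6R)-actinol, enol triflate, Sonogashira coupling (C6–C7), C-desilylation.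

Key step: step 10

Remark: (4R,6R)-actinol and (R)-α-ionone are assumed to be purchasable in enantiopure form; all polyene work is assumed to be done under argon in dim light.

Step 1
Reactants: 1 (4R,6R)-4-hydroxy-2,2,6-trimethylcyclohexan-1-one (actinol)
Product: 2 (4R,6R)-4-[(tert-butyldimethylsilyl)oxy]-2,2,6-trimethylcyclohexan-1-one
Conditions: TBSCl, imidazole, DMF, rt
Reagents that add atoms: tert-butyldimethylsilyl chloride, CC(C)(C)[Si](C)(C)Cl
Why: Silyl ether protection of the unhindered secondary alcohol masks the hydroxyl against the amide base of step 2 and the organometallic reagents of step 10 without affecting either stereocentre.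

Step 2
Reactants: 2 (4R,6R)-4-[(tert-butyldimethylsilyl)oxy]-2,2,6-trimethylcyclohexan-1-one
Product: 4 (4R)-4-[(tert-butyldimethylsilyl)oxy]-2,6,6-trimethylcyclohex-1-en-1-yl trifluoromethanesulfonate, via lithium enolate 3 (not isolated)
Conditions: LiN(i-Pr)2 (commercial solution), THF, −78 to 0 °C; then PhNTf2, −78 °C to rt
Reagents that add atoms: N-phenylbis(trifluoromethanesulfonimide), O=S(=O)(N(c1ccccc1)S(=O)(=O)C(F)(F)F)C(F)(F)F
Why: Enol triflate formation by enolisation and O-sulfonylation gives a single regioisomer because only C6 of the ketone carries an α-hydrogen (C2 is quaternary), and it deliberately removes the C6 stereocentre while the silyloxy-bearing centre is retained.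

Step 3
Reactants: 4 (4R)-4-[(tert-butyldimethylsilyl)oxy]-2,6,6-trimethylcyclohex-1-en-1-yl trifluoromethanesulfonate
Product: 5 tert-butyldimethyl({(1R)-3,5,5-trimethyl-4-[(trimethylsilyl)ethynyl]cyclohex-3-en-1-yl}oxy)silane
Conditions: Me3SiC≡CH, PdCl2(PPh3)2 (cat.), CuI (cat.), Et3N, DMF, 50 °C
Reagents that add atoms: ethynyltrimethylsilane, C#C[Si](C)(C)C
Why: Sonogashira coupling of the alkenyl triflate with a sterically undemanding terminal alkyne forms the C6–C7 bond at the position fixed by the triflate despite the flanking quaternary carbon.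

Step 4
Reactants: 5 tert-butyldimethyl({(1R)-3,5,5-trimethyl-4-[(trimethylsilyl)ethynyl]cyclohex-3-en-1-yl}oxy)silane
Product: 6 tert-butyl{[(1R)-4-ethynyl-3,5,5-trimethylcyclohex-3-en-1-yl]oxy}dimethylsilane
Conditions: K2CO3 (0.2 equiv), MeOH, rt
Reagents that add atoms: none
Why: Base-catalysed methanolysis of the alkynyl C–Si bond (protodesilylation) is selective because the secondary tert-butyldimethylsilyl ether is stable to K2CO3 in methanol.

Step 5
Reactants: 7 (R)-α-ionone, (3E)-4-[(1R)-2,6,6-trimethylcyclohex-2-en-1-yl]but-3-en-2-one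
Product: 8 (1E)-3-methyl-1-[(1R)-2,6,6-trimethylcyclohex-2-en-1-yl]penta-1,4-dien-3-ol (both C3 epimers)
Conditions: CH2=CHMgBr, THF, −20 to 0 °C; aq. NH4Cl
Reagents that add atoms: vinylmagnesium bromide, C=C[Mg]Br
Why: Grignard 1,2-addition to the ketone at low temperature forms the new carbinol centre without control as two epimers, which is harmless because that carbon becomes sp2 in step 6, and the cold conditions leave the C6' stereocentre of 7 untouched.

Step 6
Reactants: 8 (1E)-3-methyl-1-[(1R)-2,6,6-trimethylcyclohex-2-en-1-yl]penta-1,4-dien-3-ol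
Product: 9 {(2E,4E)-3-methyl-5-[(1R)-2,6,6-trimethylcyclohex-2-en-1-yl]penta-2,4-dien-1-yl}triphenylphosphonium bromide
Conditions: PPh3·HBr, MeOH, 0 °C to rt; crystallise
Reagents that add atoms: triphenylphosphine hydrobromide, [Br-].c1ccc(cc1)[PH+](c1ccccc1)c1ccccc1
Why: In this SN1-type allylic transposition the acid ionises the tertiary bis-allylic alcohol to a pentadienyl cation that PPh3 captures at its unhindered primary terminus, which should give the thermodynamically preferred (2E,4E) salt without involving the C6' stereocentre.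

Step 7
Reactants: 9 {(2E,4E)-3-methyl-5-[(1R)-2,6,6-trimethylcyclohex-2-en-1-yl]penta-2,4-dien-1-yl}triphenylphosphonium bromide; 10 (2E,4E,6E)-2,7-dimethylocta-2,4,6-trienedial
Product: 12 (2E,4E,6E,8E,10E,12E)-2,7,11-trimethyl-13-[(1R)-2,6,6-trimethylcyclohex-2-en-1-yl]trideca-2,4,6,8,10,12-hexaenal, via C15 ylide 11 (not isolated)
Conditions: NaOMe, MeOH/CH2Cl2, 0 °C, 10 (3 equiv); then heptane, 90 °C
Reagents that add atoms: none
Why: Wittig olefination of the allylic ylide 11 with an excess of the symmetrical dialdehyde should stop at mono-condensation, and heating equilibrates the sterically hindered cis isomer of the new C11'=C12' bond to the all-E hexaenal.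

Step 8
Reactants: 12 (2E,4E,6E,8E,10E,12E)-2,7,11-trimethyl-13-[(1R)-2,6,6-trimethylcyclohex-2-en-1-yl]trideca-2,4,6,8,10,12-hexaenal
Product: 14 (2E,4E,6E,8E,10E,12E,14E)-4,9,13-trimethyl-15-[(1R)-2,6,6-trimethylcyclohex-2-en-1-yl]pentadeca-2,4,6,8,10,12,14-heptaenal, via dioxolane acetal 13 (not isolated)
Conditions: (1,3-dioxolan-2-ylmethyl)triphenylphosphonium bromide, KOt-Bu, THF, 0 °C (ylide preformed); 12, 0 °C to rt; then 1 M aq. HCl, THF, rt
Reagents that add atoms: (1,3-dioxolan-2-ylmethyl)triphenylphosphonium bromide, [Br-].C1COC(C[P+](c2ccccc2)(c2ccccc2)c2ccccc2)O1; water, O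
Why: Wittig two-carbon homologation with a masked formylmethylene ylide is followed by dilute-acid hydrolysis of the acetal, which should also equilibrate the hindered cis isomer of the new C11=C12 bond to the favoured E geometry.

Step 9
Reactants: 14 (2E,4E,6E,8E,10E,12E,14E)-4,9,13-trimethyl-15-[(1R)-2,6,6-trimethylcyclohex-2-en-1-yl]pentadeca-2,4,6,8,10,12,14-heptaenal
Product: 15 (6R)-6-[(1E,3E,5E,7E,9E,11E,13E)-16,16-dibromo-3,7,12-trimethylhexadeca-1,3,5,7,9,11,13,15-octaen-1-yl]-1,5,5-trimethylcyclohex-1-ene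
Conditions: CBr4, PPh3, Zn, CH2Cl2, rt (ylide preformed); then 14, 0 °C, dark
Reagents that add atoms: carbon tetrabromide, BrC(Br)(Br)Br
Why: In this Ramirez dibromoolefination (first half of the Corey–Fuchs sequence) the ylide Ph3P=CBr2, generated with Zn so that no Ph3PBr2 is present, condenses with the formyl group in a Wittig reaction under neutral conditions that the polyene and the C6' stereocentre should tolerate.

Step 10
Reactants: 6 tert-butyl{[(1R)-4-ethynyl-3,5,5-trimethylcyclohex-3-en-1-yl]oxy}dimethylsilane; 15 (6R)-6-[(1E,3E,5E,7E,9E,11E,13E)-16,16-dibromo-3,7,12-trimethylhexadeca-1,3,5,7,9,11,13,15-octaen-1-yl]-1,5,5-trimethylcyclohex-1-ene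
Product: 19 tert-butyldimethyl{[(3R,6'R)-7,8-didehydro-β,ε-caroten-3-yl]oxy}silane, via lithium acetylide 16 (not isolated), via alkynylzinc bromide 17 (not isolated), via bromoenyne 18 (not isolated)
Conditions: 6 (1.1 equiv), n-BuLi, THF, −78 °C; ZnBr2, −78 to 0 °C; 15, PdCl2(DPEphos) (5 mol %), THF, 0 °C to rt; then Me2Zn (2 equiv), Pd(P(t-Bu)3)2 (5 mol %), rt, dark; aq. NH4Cl
Reagents that add atoms: dimethylzinc, C[Zn]C
Why: Zerovalent palladium generated from PdCl2(DPEphos) should insert into the C9–Br bond of 15 that lies trans to C11 (cis only to the hydrogen on C10, hence less hindered), and transmetalation from alkynylzinc bromide 17 followed by reductive elimination forms the C8–C9 bond to give bromoenyne 18; Pd(P(t-Bu)3)2 then activates the remaining, slower C9–Br bond, which is coupled with Me2Zn with retention so that C19 ends up cis to C11, that is the (9E)-enyne. The closest known reaction type is the trans-selective Negishi monoalkynylation of 1,1-dibromo-1-alkenes followed by stereoretentive palladium-catalysed methylation of the resulting (Z)-bromoenyne, an established route to (E)-3-methylalk-3-en-1-ynes, run here in one pot as a three-component coupling. No ring is closed and no stereocentre is created; C3 and C6' are remote from the reacting carbon and are carried through unchanged. The selectivities needed are (a) mono- over dialkynylation, secured by the rate difference between the two bromines at 0 °C with only a slight excess of 17, and (b) geometric fidelity at C9=C10, secured in the first coupling by the steric bias of the C10 substituent and in the second by the bulky, electron-rich phosphine, which should let transmetalation and reductive elimination outrun isomerisation of the alkenylpalladium intermediate. In one operation the step makes two C–C bonds at C9, installs C19, fixes the only trisubstituted enyne geometry and unites both enantiopure end groups into the complete C40 skeleton.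

Step 11
Reactants: 19 tert-butyldimethyl{[(3R,6'R)-7,8-didehydro-β,ε-caroten-3-yl]oxy}silane
Product: 20 (3R,6'R)-7,8-didehydro-β,ε-caroten-3-ol
Conditions: Bu4NF, THF, 0 °C to rt, dark
Reagents that add atoms: none
Why: Fluoride-mediated cleavage of the silyl ether, driven by Si–F bond formation, should release the C3 alcohol with retention because the C–O bond is not broken, and it leaves the enyne, the polyene and C6' untouched.

Compound list
1 | (4R,6R)-4-hydroxy-2,2,6-trimethylcyclohexan-1-one (actinol) | O=C1[C@H](C)C[C@@H](O)CC1(C)C | starting material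
2 | (4R,6R)-4-[(tert-butyldimethylsilyl)oxy]-2,2,6-trimethylcyclohexan-1-one | O=C1[C@H](C)C[C@@H](O[Si](C)(C)C(C)(C)C)CC1(C)C | intermediate
3 | lithium (4R)-4-[(tert-butyldimethylsilyl)oxy]-2,6,6-trimethylcyclohex-1-en-1-olate | [Li]OC1=C(C)C[C@@H](O[Si](C)(C)C(C)(C)C)CC1(C)C | intermediate
4 | (4R)-4-[(tert-butyldimethylsilyl)oxy]-2,6,6-trimethylcyclohex-1-en-1-yl trifluoromethanesulfonate | O=S(=O)(OC1=C(C)C[C@@H](O[Si](C)(C)C(C)(C)C)CC1(C)C)C(F)(F)F | intermediate
5 | tert-butyldimethyl({(1R)-3,5,5-trimethyl-4-[(trimethylsilyl)ethynyl]cyclohex-3-en-1-yl}oxy)silane | C[Si](C)(C)C#CC1=C(C)C[C@@H](O[Si](C)(C)C(C)(C)C)CC1(C)C | intermediate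
6 | tert-butyl{[(1R)-4-ethynyl-3,5,5-trimethylcyclohex-3-en-1-yl]oxy}dimethylsilane | C#CC1=C(C)C[C@@H](O[Si](C)(C)C(C)(C)C)CC1(C)C | intermediate
7 | (R)-α-ionone, (3E)-4-[(1R)-2,6,6-trimethylcyclohex-2-en-1-yl]but-3-en-2-one | CC1=CCCC(C)(C)[C@H]1/C=C/C(C)=O | starting material
8 | (1E)-3-methyl-1-[(1R)-2,6,6-trimethylcyclohex-2-en-1-yl]penta-1,4-dien-3-ol (both C3 epimers) | CC1=CCCC(C)(C)[C@H]1/C=C/C(C)(O)C=C | intermediate
9 | {(2E,4E)-3-methyl-5-[(1R)-2,6,6-trimethylcyclohex-2-en-1-yl]penta-2,4-dien-1-yl}triphenylphosphonium bromide | CC1=CCCC(C)(C)[C@H]1/C=C/C(C)=C/C[P+](c1ccccc1)(c1ccccc1)c1ccccc1.[Br-] | intermediate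
10 | (2E,4E,6E)-2,7-dimethylocta-2,4,6-trienedial | O=C/C(C)=C/C=C/C=C(C)/C=O | starting material
11 | {(2E,4E)-3-methyl-5-[(1R)-2,6,6-trimethylcyclohex-2-en-1-yl]penta-2,4-dien-1-ylidene}triphenylphosphorane | CC1=CCCC(C)(C)[C@H]1/C=C/C(C)=C/C=P(c1ccccc1)(c1ccccc1)c1ccccc1 | intermediate
12 | (2E,4E,6E,8E,10E,12E)-2,7,11-trimethyl-13-[(1R)-2,6,6-trimethylcyclohex-2-en-1-yl]trideca-2,4,6,8,10,12-hexaenal | CC1=CCCC(C)(C)[C@H]1/C=C/C(C)=C/C=C/C(C)=C/C=C/C=C(C)/C=O | intermediate
13 | 2-{(3E,5E,7E,9E,11E,13E)-3,8,12-trimethyl-14-[(1R)-2,6,6-trimethylcyclohex-2-en-1-yl]tetradeca-1,3,5,7,9,11,13-heptaen-1-yl}-1,3-dioxolane (1E/1Z mixture) | CC1=CCCC(C)(C)[C@H]1/C=C/C(C)=C/C=C/C(C)=C/C=C/C=C(C)/C=CC1OCCO1 | intermediate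
14 | (2E,4E,6E,8E,10E,12E,14E)-4,9,13-trimethyl-15-[(1R)-2,6,6-trimethylcyclohex-2-en-1-yl]pentadeca-2,4,6,8,10,12,14-heptaenal | CC1=CCCC(C)(C)[C@H]1/C=C/C(C)=C/C=C/C(C)=C/C=C/C=C(C)/C=C/C=O | intermediate
15 | (6R)-6-[(1E,3E,5E,7E,9E,11E,13E)-16,16-dibromo-3,7,12-trimethylhexadeca-1,3,5,7,9,11,13,15-octaen-1-yl]-1,5,5-trimethylcyclohex-1-ene | CC1=CCCC(C)(C)[C@H]1/C=C/C(C)=C/C=C/C(C)=C/C=C/C=C(C)/C=C/C=C(Br)Br | intermediate
16 | ({(4R)-4-[(tert-butyldimethylsilyl)oxy]-2,6,6-trimethylcyclohex-1-en-1-yl}ethynyl)lithium | [Li]C#CC1=C(C)C[C@@H](O[Si](C)(C)C(C)(C)C)CC1(C)C | intermediate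
17 | bromo({(4R)-4-[(tert-butyldimethylsilyl)oxy]-2,6,6-trimethylcyclohex-1-en-1-yl}ethynyl)zinc | Br[Zn]C#CC1=C(C)C[C@@H](O[Si](C)(C)C(C)(C)C)CC1(C)C | intermediate
18 | (3R,6'R,9Z)-9-bromo-3-[(tert-butyldimethylsilyl)oxy]-7,8-didehydro-19-nor-β,ε-carotene | CC1=CCCC(C)(C)[C@H]1/C=C/C(C)=C/C=C/C(C)=C/C=C/C=C(C)/C=C/C=C(\Br)C#CC1=C(C)C[C@@H](O[Si](C)(C)C(C)(C)C)CC1(C)C | intermediate
19 | tert-butyldimethyl{[(3R,6'R)-7,8-didehydro-β,ε-caroten-3-yl]oxy}silane | CC1=CCCC(C)(C)[C@H]1/C=C/C(C)=C/C=C/C(C)=C/C=C/C=C(C)/C=C/C=C(\C)C#CC1=C(C)C[C@@H](O[Si](C)(C)C(C)(C)C)CC1(C)C | intermediate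
20 | (3R,6'R)-7,8-didehydro-β,ε-caroten-3-ol | CC1=CCCC(C)(C)[C@H]1/C=C/C(C)=C/C=C/C(C)=C/C=C/C=C(C)/C=C/C=C(\C)C#CC1=C(C)C[C@@H](O)CC1(C)C | target

Total step count: 11.
Longest linear sequence: 7 steps (steps 5 to 11, from 7); the ring-A branch (steps 1 to 4) joins at step 10.

Steps most likely to fail

Step 10. What may go wrong: erosion of the C9=C10 geometry through isomerisation of the alkenylpalladium intermediate during the methylation stage, over-alkynylation of the gem-dibromide, or slow decomposition of the polyene in the presence of the organozinc reagents. The fallback sets out from alkyne 6 and aldehyde 12 and returns at 19: the C8–C9 bond would be made first on a small acceptor, and the two large pieces joined afterwards by olefination at C11=C12. Addition of 6 across ethyl but-2-ynoate, catalysed by Pd(OAc)2 and tris(2,6-dimethoxyphenyl)phosphine (syn hydroalkynylation of an ynoate), should give ethyl (2E)-5-{(4R)-4-[(tert-butyldimethylsilyl)oxy]-2,6,6-trimethylcyclohex-1-en-1-yl}-3-methylpent-2-en-4-ynoate F1. Reduction with i-Bu2AlH (CH2Cl2, −78 °C) would give (2E)-5-{(4R)-4-[(tert-butyldimethylsilyl)oxy]-2,6,6-trimethylcyclohex-1-en-1-yl}-3-methylpent-2-en-4-yn-1-ol F2. PPh3·HBr (CH2Cl2, 0 °C) would convert it into {(2E)-5-{(4R)-4-[(tert-butyldimethylsilyl)oxy]-2,6,6-trimethylcyclohex-1-en-1-yl}-3-methylpent-2-en-4-yn-1-yl}triphenylphosphonium bromide F3. NaOMe would generate {(2E)-5-{(4R)-4-[(tert-butyldimethylsilyl)oxy]-2,6,6-trimethylcyclohex-1-en-1-yl}-3-methylpent-2-en-4-yn-1-ylidene}triphenylphosphorane F4, whose Wittig reaction with 12, followed by brief thermal equilibration of the new C11=C12 bond, should deliver 19.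

Step 9. What may go wrong: degradation or E/Z scrambling of the electron-rich heptaenal by electrophilic bromophosphonium species, and sluggish condensation at the strongly deactivated vinylogous formyl group. The fallback sets out from dialdehyde 10 and ylide 11 (from salt 9), bypasses 12 to 14 and returns at 15: the CBr2 terminus would be installed on the robust triene before the chiral end group is attached. Mono-Wittig reaction of excess 10 with Ph3P=CHCHO (toluene, 80 °C) should give (2E,4E,6E,8E)-2,7-dimethyldeca-2,4,6,8-tetraenedial F5. One equivalent of Ph3P=CBr2 (from CBr4, PPh3 and Zn, CH2Cl2, −20 °C) should react at the unbranched, less hindered formyl group to give (2E,4E,6E,8E)-11,11-dibromo-2,7-dimethylundeca-2,4,6,8,10-pentaenal F6. Wittig reaction of F6 with ylide 11 and thermal equilibration of the new C11'=C12' bond would then give 15.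

Step 8. What may go wrong: incomplete cis-to-trans equilibration at the new C11=C12 bond, or acid-induced migration of the ring-B double bond with loss of the C6' stereocentre during acetal hydrolysis. The fallback sets out from 12 and returns at 14 without mineral acid. Horner–Wadsworth–Emmons reaction of 12 with diethyl (cyanomethyl)phosphonate and NaH (THF, 0 °C) should give (2E,4E,6E,8E,10E,12E,14E)-4,9,13-trimethyl-15-[(1R)-2,6,6-trimethylcyclohex-2-en-1-yl]pentadeca-2,4,6,8,10,12,14-heptaenenitrile F7. Reduction with i-Bu2AlH (toluene, −78 °C) to the aldimine and hydrolysis on wet silica gel would then give 14.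

Further compounds
F1 | step 10 | ethyl (2E)-5-{(4R)-4-[(tert-butyldimethylsilyl)oxy]-2,6,6-trimethylcyclohex-1-en-1-yl}-3-methylpent-2-en-4-ynoate | CCOC(=O)/C=C(\C)C#CC1=C(C)C[C@@H](O[Si](C)(C)C(C)(C)C)CC1(C)C
F2 | step 10 | (2E)-5-{(4R)-4-[(tert-butyldimethylsilyl)oxy]-2,6,6-trimethylcyclohex-1-en-1-yl}-3-methylpent-2-en-4-yn-1-ol | OC/C=C(\C)C#CC1=C(C)C[C@@H](O[Si](C)(C)C(C)(C)C)CC1(C)C
F3 | step 10 | {(2E)-5-{(4R)-4-[(tert-butyldimethylsilyl)oxy]-2,6,6-trimethylcyclohex-1-en-1-yl}-3-methylpent-2-en-4-yn-1-yl}triphenylphosphonium bromide | [Br-].c1ccc(cc1)[P+](c1ccccc1)(c1ccccc1)C/C=C(\C)C#CC1=C(C)C[C@@H](O[Si](C)(C)C(C)(C)C)CC1(C)C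
F4 | step 10 | {(2E)-5-{(4R)-4-[(tert-butyldimethylsilyl)oxy]-2,6,6-trimethylcyclohex-1-en-1-yl}-3-methylpent-2-en-4-yn-1-ylidene}triphenylphosphorane | c1ccc(cc1)P(c1ccccc1)(c1ccccc1)=C/C=C(\C)C#CC1=C(C)C[C@@H](O[Si](C)(C)C(C)(C)C)CC1(C)C
F5 | step 9 | (2E,4E,6E,8E)-2,7-dimethyldeca-2,4,6,8-tetraenedial | O=C/C(C)=C/C=C/C=C(C)/C=C/C=O
F6 | step 9 | (2E,4E,6E,8E)-11,11-dibromo-2,7-dimethylundeca-2,4,6,8,10-pentaenal | O=C/C(C)=C/C=C/C=C(C)/C=C/C=C(Br)Br
F7 | step 8 | (2E,4E,6E,8E,10E,12E,14E)-4,9,13-trimethyl-15-[(1R)-2,6,6-trimethylcyclohex-2-en-1-yl]pentadeca-2,4,6,8,10,12,14-heptaenenitrile | CC1=CCCC(C)(C)[C@H]1/C=C/C(C)=C/C=C/C(C)=C/C=C/C=C(C)/C=C/C#N
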